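The C1–C5 bond (C1 = cyclopentane CH bearing the side chain, C5 = spiro carbon) is formed by a thermal intramolecular ene reaction that copies the bisabolane-to-acorane folding of the biosynthesis. The precursor is a 3-alkylcyclohex-2-enone whose prenyl terminus is the ene donor: its CH adds to the enone β-carbon (C5) while a methyl hydrogen passes to the α-carbon (C6). In one operation the cyclopentane ring, the spiro quaternary centre and C1 are created and an isopropenyl group is left for the butenolide side chain. The step exploits the array H–C6–C5–C1–C(CH3)=CH2, an ene retron once C7 of the six-membered ring is a ketone.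

Key step: step 4

Assumption: (R)-6-methylhept-5-en-2-ol is taken as purchasable in enantiopure form (it is also accessible by enzymatic resolution of the racemate).
Labels used for the spirocycle: cyclopentane C1 (side chain), C2, C3, C4 (methyl), spiro C5; six-membered ring C6 (CH2), C7, C8 (methyl), C9 (oxygen in the target), C10 (CH2); side chain C1' (CH–CH3) and C2'.

Step 1
Reactants: 1 (R)-6-methylhept-5-en-2-ol
Product: 2 (R)-6-methylhept-5-en-2-yl 4-methylbenzenesulfonate
Conditions: TsCl, pyridine, DMAP (cat.), CH2Cl2, 0 °C to rt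
Reagents that add atoms: 4-methylbenzenesulfonyl chloride, Cc1ccc(cc1)S(Cl)(=O)=O
Why: O-sulfonylation of the secondary alcohol leaves the carbinol configuration untouched and makes it a leaving group.

Step 2
Reactants: 2 (R)-6-methylhept-5-en-2-yl 4-methylbenzenesulfonate; 3 4-bromo-2-methoxy-1-methylbenzene
Product: 6 (S)-2-methoxy-1-methyl-4-(6-methylhept-5-en-2-yl)benzene, via aryllithium 4 (not isolated), via lithium diarylcuprate 5 (not isolated)
Conditions: 3, t-BuLi (2 equiv), Et2O, −78 °C; CuI (0.5 equiv), −40 °C; then 2, −40 to 0 °C; NH4Cl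
Reagents that add atoms: none
Why: SN2 substitution of the secondary tosylate by a Gilman diarylcuprate proceeds with inversion, so the (R)-carbinol carbon becomes the (S)-benzylic centre that is C4 of the target.

Step 3
Reactants: 6 (S)-2-methoxy-1-methyl-4-(6-methylhept-5-en-2-yl)benzene
Product: 9 6-methyl-3-[(2S)-6-methylhept-5-en-2-yl]cyclohex-2-en-1-one (C6 epimers), via Birch dienol ether 7 (not isolated), via deconjugated enone 8 (not isolated)
Conditions: Li, NH3(l), THF, t-BuOH, −78 to −33 °C; NH4Cl; then 1 M HCl, THF, rt (short contact)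
Reagents that add atoms: water, O
Why: Birch reduction leaves the ring double bonds on the methoxy/methyl and alkyl-bearing carbons, and acid hydrolysis of the enol ether with conjugation gives the 3-alkyl enone without touching C4 (the epimeric ring methyl carbon is erased in step 5).

Step 4
Reactants: 9 6-methyl-3-[(2S)-6-methylhept-5-en-2-yl]cyclohex-2-en-1-one
Product: 10 (1R,4S,5R)-4,8-dimethyl-1-(prop-1-en-2-yl)spiro[4.5]decan-7-one (C8 epimers)
Conditions: PhMe (0.01 M), BHT (cat.), base-washed sealed tube, 260 °C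
Reagents that add atoms: none
Why: Concerted intramolecular Alder-ene reaction (type 1, 1,6-diene): the prenyl CH (C1) bonds to the enone β-carbon (C5) while an allylic methyl hydrogen is passed suprafacially to the α-carbon (C6) and the ene double bond shifts into the isopropenyl group. The closest known reactions are the thermal ene cyclisations of cyclohexenes carrying a 1,5-dimethylhex-4-enyl chain to 1-isopropenylspiro[4.5]decanes (acorane skeleton) and ene reactions with enones as enophiles. The cyclopentane closes in the 5-exo mode across the three-carbon tether, C6 staying outside the new ring and the six-membered ring staying intact. C1 is controlled by the pericyclic geometry, since the isopropenyl carbon must lie over C6 to deliver the hydrogen and therefore ends cis to C6; C5 is controlled by the preset C4 centre, whose hydrogen lies near the enone plane beside the vinylic C6–H (allylic strain) so that the C4 methyl is pseudo-equatorial, cis to C10 and remote from the ene unit. The step needs five-ring closure at the substituted β-carbon and one enone face: conjugation to the carbonyl polarises C5 for attack by C1, the tether length allows only the five-membered transition state without strain, and high dilution with BHT suppresses intermolecular paths. The C8 methyl remains a mixture that step 5 removes.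

Step 5
Reactants: 10 (1R,4S,5R)-4,8-dimethyl-1-(prop-1-en-2-yl)spiro[4.5]decan-7-one
Product: 11 (1R,4S,5R)-4,8-dimethyl-1-(prop-1-en-2-yl)spiro[4.5]dec-8-en-7-one
Conditions: IBX, DMSO/PhF, 75 °C
Reagents that add atoms: none
Why: IBX dehydrogenation of the ketone can only run towards C8–C9 because the other α-carbon (C6) is attached to the quaternary C5, and it removes the stereo-mixture at C8.

Step 6
Reactants: 11 (1R,4S,5R)-4,8-dimethyl-1-(prop-1-en-2-yl)spiro[4.5]dec-8-en-7-one
Product: 12 (1R,4S,5R,8S,9S)-8,9-epoxy-4,8-dimethyl-1-(prop-1-en-2-yl)spiro[4.5]decan-7-one (epoxide on the ring face of C1)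
Conditions: 30% H2O2, NaOH, MeOH, 0 °C
Reagents that add atoms: hydrogen peroxide, OO
Why: Weitz–Scheffer nucleophilic epoxidation, in which hydroperoxide should add to C9 axially and syn to the axial C5 substituent, expected to be C1 (its hydrogen, not a methyl as on C4, points over C10), so that the oxygen lies on the ring face of C1 and fixes the future C9 configuration.

Step 7
Reactants: 12 (1R,4S,5R,8S,9S)-8,9-epoxy-4,8-dimethyl-1-(prop-1-en-2-yl)spiro[4.5]decan-7-one
Product: 14 (1R,4S,5S,9S)-4,8-dimethyl-1-(prop-1-en-2-yl)spiro[4.5]dec-7-en-9-ol, via epoxy hydrazone 13 (not isolated)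
Conditions: N2H4·H2O, AcOH (cat.), MeOH, Ar, 0 °C to rt
Reagents that add atoms: none
Why: Wharton transposition, in which the epoxy hydrazone fragments with loss of N2 to the allylic alcohol, moving the double bond to C7=C8 and keeping the C9–O configuration set in step 6.

Step 8
Reactants: 14 (1R,4S,5S,9S)-4,8-dimethyl-1-(prop-1-en-2-yl)spiro[4.5]dec-7-en-9-ol; 15 3-phenylpropanoyl chloride
Product: 16 (1R,4S,5S,9S)-4,8-dimethyl-1-(prop-1-en-2-yl)spiro[4.5]dec-7-en-9-yl 3-phenylpropanoate
Conditions: pyridine, DMAP (cat.), CH2Cl2, 0 °C to rt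
Reagents that add atoms: none
Why: DMAP-catalysed acylation of the secondary allylic alcohol at oxygen, with retention at C9.

Step 9
Reactants: 16 (1R,4S,5S,9S)-4,8-dimethyl-1-(prop-1-en-2-yl)spiro[4.5]dec-7-en-9-yl 3-phenylpropanoate
Product: 18 (1R,4S,5S,9S)-1-[(2S)-1-hydroxypropan-2-yl]-4,8-dimethylspiro[4.5]dec-7-en-9-yl 3-phenylpropanoate, via B-alkyl-9-BBN adduct 17 (not isolated)
Conditions: 9-BBN, THF, 0 °C to rt; then 30% H2O2, aq NaOAc, 0 °C
Reagents that add atoms: hydrogen peroxide, OO
Why: Anti-Markovnikov hydroboration–oxidation, in which 9-BBN adds only to the 1,1-disubstituted isopropenyl group and, with C1–H eclipsing the double bond, from the face away from the quaternary C5 (the sense known for 20-methylene steroids), which should give (S)-C1', while buffered peroxide spares the ester.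

Step 10
Reactants: 18 (1R,4S,5S,9S)-1-[(2S)-1-hydroxypropan-2-yl]-4,8-dimethylspiro[4.5]dec-7-en-9-yl 3-phenylpropanoate
Product: 19 (1R,4S,5S,9S)-4,8-dimethyl-1-[(2S)-1-oxopropan-2-yl]spiro[4.5]dec-7-en-9-yl 3-phenylpropanoate
Conditions: Dess–Martin periodinane, NaHCO3, CH2Cl2, 0 °C to rt
Reagents that add atoms: none
Why: Dess–Martin oxidation of the primary alcohol under buffered, non-basic conditions should keep the α-stereocentre C1' intact.

Step 11
Reactants: 19 (1R,4S,5S,9S)-4,8-dimethyl-1-[(2S)-1-oxopropan-2-yl]spiro[4.5]dec-7-en-9-yl 3-phenylpropanoate; 20 3-methylfuran-2(5H)-one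
Product: 23 target CNP0260277.1 [(1R,4S,5S,9S)-4,8-dimethyl-1-[(1Z,2S)-1-(4-methyl-5-oxofuran-2(5H)-ylidene)propan-2-yl]spiro[4.5]dec-7-en-9-yl 3-phenylpropanoate], via silyloxyfuran 21 (not isolated), via silyl aldol adduct 22 (not isolated)
Conditions: TBSOTf, i-Pr2NEt, CH2Cl2, 0 °C to rt; then DBU, rt
Reagents that add atoms: none
Why: Vinylogous Mukaiyama aldol addition of the 2-silyloxyfuran formed in the flask at its 5-position, followed by DBU-induced E1cB loss of silanolate, gives the γ-ylidenebutenolide, the Z isomer being favoured because it avoids allylic strain between the branched substituent and the ring C4–H.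

Compound list
1 | (R)-6-methylhept-5-en-2-ol | C[C@@H](O)CCC=C(C)C | starting material
2 | (R)-6-methylhept-5-en-2-yl 4-methylbenzenesulfonate | C[C@@H](OS(=O)(=O)c1ccc(C)cc1)CCC=C(C)C | intermediate
3 | 4-bromo-2-methoxy-1-methylbenzene | COc1cc(Br)ccc1C | starting material
4 | (3-methoxy-4-methylphenyl)lithium | [Li]c1ccc(C)c(OC)c1 | intermediate (not isolated)
5 | lithium bis(3-methoxy-4-methylphenyl)cuprate | [Li+].COc1cc(ccc1C)[Cu-]c1ccc(C)c(OC)c1 | intermediate (not isolated)
6 | (S)-2-methoxy-1-methyl-4-(6-methylhept-5-en-2-yl)benzene | C[C@@H](CCC=C(C)C)c1ccc(C)c(OC)c1 | intermediate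
7 | 1-methoxy-2-methyl-5-[(2S)-6-methylhept-5-en-2-yl]cyclohexa-1,4-diene | COC1=C(C)CC=C([C@@H](C)CCC=C(C)C)C1 | intermediate (not isolated)
8 | 2-methyl-5-[(2S)-6-methylhept-5-en-2-yl]cyclohex-4-en-1-one | CC1CC=C(CC1=O)[C@@H](C)CCC=C(C)C | intermediate (not isolated)
9 | 6-methyl-3-[(2S)-6-methylhept-5-en-2-yl]cyclohex-2-en-1-one | CC1CCC(=CC1=O)[C@@H](C)CCC=C(C)C | intermediate
10 | (1R,4S,5R)-4,8-dimethyl-1-(prop-1-en-2-yl)spiro[4.5]decan-7-one | CC(=C)[C@H]1CC[C@H](C)[C@@]12CC(=O)C(C)CC2 | intermediate
11 | (1R,4S,5R)-4,8-dimethyl-1-(prop-1-en-2-yl)spiro[4.5]dec-8-en-7-one | CC(=C)[C@H]1CC[C@H](C)[C@@]12CC(=O)C(C)=CC2 | intermediate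
12 | (1R,4S,5R,8S,9S)-8,9-epoxy-4,8-dimethyl-1-(prop-1-en-2-yl)spiro[4.5]decan-7-one | CC(=C)[C@H]1CC[C@H](C)[C@@]12CC(=O)[C@@]3(C)O[C@H]3C2 | intermediate
13 | hydrazone of 12 | CC(=C)[C@H]1CC[C@H](C)[C@@]12CC(=NN)[C@@]3(C)O[C@H]3C2 | intermediate (not isolated)
14 | (1R,4S,5S,9S)-4,8-dimethyl-1-(prop-1-en-2-yl)spiro[4.5]dec-7-en-9-ol | CC(=C)[C@H]1CC[C@H](C)[C@@]12CC=C(C)[C@@H](O)C2 | intermediate
15 | 3-phenylpropanoyl chloride | O=C(Cl)CCc1ccccc1 | starting material
16 | (1R,4S,5S,9S)-4,8-dimethyl-1-(prop-1-en-2-yl)spiro[4.5]dec-7-en-9-yl 3-phenylpropanoate | CC(=C)[C@H]1CC[C@H](C)[C@@]12CC=C(C)[C@@H](OC(=O)CCc3ccccc3)C2 | intermediate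
17 | B-alkyl-9-borabicyclo[3.3.1]nonane adduct of 16 (boron on C2') | C[C@H](CB1C2CCCC1CCC2)[C@H]3CC[C@H](C)[C@@]34CC=C(C)[C@@H](OC(=O)CCc5ccccc5)C4 | intermediate (not isolated)
18 | (1R,4S,5S,9S)-1-[(2S)-1-hydroxypropan-2-yl]-4,8-dimethylspiro[4.5]dec-7-en-9-yl 3-phenylpropanoate | OC[C@@H](C)[C@H]1CC[C@H](C)[C@@]12CC=C(C)[C@@H](OC(=O)CCc3ccccc3)C2 | intermediate
19 | (1R,4S,5S,9S)-4,8-dimethyl-1-[(2S)-1-oxopropan-2-yl]spiro[4.5]dec-7-en-9-yl 3-phenylpropanoate | O=C[C@@H](C)[C@H]1CC[C@H](C)[C@@]12CC=C(C)[C@@H](OC(=O)CCc3ccccc3)C2 | intermediate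
20 | 3-methylfuran-2(5H)-one | CC1=CCOC1=O | starting material
21 | tert-butyl(dimethyl)[(3-methylfuran-2-yl)oxy]silane | Cc1ccoc1O[Si](C)(C)C(C)(C)C | intermediate (not isolated)
22 | O-silyl vinylogous aldol adduct of 19 and 21 (carbinol and lactone C5 centres unassigned) | CC1=CC(OC1=O)C(O[Si](C)(C)C(C)(C)C)[C@@H](C)[C@H]2CC[C@H](C)[C@@]23CC=C(C)[C@@H](OC(=O)CCc4ccccc4)C3 | intermediate (not isolated)
23 | CNP0260277.1 | CC1=C/C(=C/[C@@H](C)[C@H]2CC[C@H](C)[C@@]23CC=C(C)[C@@H](OC(=O)CCc2ccccc2)C3)OC1=O | target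

Total step count: 11. Longest linear sequence: 11 steps (1 to 23).

Steps most likely to fail

Step 4. Addition at the fully substituted β-carbon may be slow enough that thermal decomposition competes, and closure on the other enone face would give the C5 epimer relative to C4. The fallback sets out from 6 and returns at 10. Allylic oxidation of 6 (SeO2 cat., t-BuOOH, CH2Cl2) gives the (E)-allylic alcohol F1, which is converted (MsCl, Et3N; LiCl) into the allylic chloride F2 and then (Mg, Me3SiCl, THF) into the allylsilane F3. Birch reduction with mild hydrolysis and conjugation (Li, NH3, t-BuOH; oxalic acid; DBU cat.) gives the allylsilane enone F4. TiCl4 in CH2Cl2 at −78 °C then closes the same C1–C5 bond by an intramolecular Hosomi–Sakurai addition, the silyl group leaving to give the isopropenyl ketone 10.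

Step 6. Facial selectivity of hydroperoxide addition at C9 may be poor, which would scramble the C9 configuration. The fallback sets out from 14 (as the C9 epimer mixture) and returns at 16. Oxidation with MnO2 (CH2Cl2) gives the transposed enone F5. Luche reduction (NaBH4, CeCl3·7H2O, MeOH, −78 °C) should deliver hydride axially from the C1 face and give the C9-epimeric alcohol F6. Mitsunobu esterification with 3-phenylpropanoic acid (PPh3, DIAD, THF) inverts C9 and gives 16 directly.

Step 11. The hindered α-branched aldehyde may epimerise at C1' under silyl triflate and amine base, and the elimination may not be fully Z-selective. The fallback sets out from 19 and returns at 23. Colvin homologation (TMSCHN2, LDA, THF, −78 °C to rt) gives the terminal alkyne F7. Separately, propargyl alcohol is carbomagnesiated and iodinated (MeMgBr, CuI cat.; I2) to (Z)-3-iodo-2-methylprop-2-en-1-ol F8, and oxidised (CrO3, H2SO4, acetone) to (Z)-3-iodo-2-methylprop-2-enoic acid F9. CuI with K2CO3 in DMF at 55 °C couples F7 with F9, and the enynoic acid lactonises 5-exo-dig in the same flask to the (Z)-ylidenebutenolide 23.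

Further compounds
F1 | step 4 | (2E,6S)-6-(3-methoxy-4-methylphenyl)-2-methylhept-2-en-1-ol | OC/C(C)=C/CC[C@H](C)c1ccc(C)c(OC)c1
F2 | step 4 | 4-[(2S,5E)-7-chloro-6-methylhept-5-en-2-yl]-2-methoxy-1-methylbenzene | ClC/C(C)=C/CC[C@H](C)c1ccc(C)c(OC)c1
F3 | step 4 | [(2E,6S)-6-(3-methoxy-4-methylphenyl)-2-methylhept-2-en-1-yl]trimethylsilane | C[Si](C)(C)C/C(C)=C/CC[C@H](C)c1ccc(C)c(OC)c1
F4 | step 4 | 6-methyl-3-[(2S,5E)-6-methyl-7-(trimethylsilyl)hept-5-en-2-yl]cyclohex-2-en-1-one | CC1CCC(=CC1=O)[C@@H](C)CC/C=C(\C)C[Si](C)(C)C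
F5 | step 6 | (1R,4S,5S)-4,8-dimethyl-1-(prop-1-en-2-yl)spiro[4.5]dec-7-en-9-one | CC(=C)[C@H]1CC[C@H](C)[C@@]12CC=C(C)C(=O)C2
F6 | step 6 | (1R,4S,5S,9R)-4,8-dimethyl-1-(prop-1-en-2-yl)spiro[4.5]dec-7-en-9-ol | CC(=C)[C@H]1CC[C@H](C)[C@@]12CC=C(C)[C@H](O)C2
F7 | step 11 | (1R,4S,5S,9S)-1-[(2S)-but-3-yn-2-yl]-4,8-dimethylspiro[4.5]dec-7-en-9-yl 3-phenylpropanoate | C#C[C@@H](C)[C@H]1CC[C@H](C)[C@@]12CC=C(C)[C@@H](OC(=O)CCc3ccccc3)C2
F8 | step 11 | (Z)-3-iodo-2-methylprop-2-en-1-ol | OC/C(C)=C\I
F9 | step 11 | (Z)-3-iodo-2-methylprop-2-enoic acid | OC(=O)/C(C)=C\I
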